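**Retrosynthetic overview**
- Target ⇒ crossed Claisen condensation at the diketone CH2 (silyl ether removed last): all-trans cyclohexene methyl ester + dehydrozingerone.
- Cyclohexene ester ⇒ one carbene/palladium annulation. The β-carbon of silylated coniferaldehyde, made nucleophilic as a homoenolate, bonds to the CH2 end of a but-2-ene bis-electrophile (ring C5–C6); the α-carbon then bonds to its benzylic end (ring C1–C2).
- Bis-electrophile (primary carbonate, benzylic acetate, 4R) ⇒ 3,4-dimethoxybenzaldehyde + methyl propargyl carbonate by asymmetric alkenylzinc addition and acetylation.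
- Rings: the arenes are bought; the cyclohexene is the only ring made, closed in the key step. C6 comes from the carbene, C2 from the acetate by stereospecific substitution, and C1 is the thermodynamic (all-equatorial) centre.

Assumption: the senses of induction of the two chiral catalysts (amino alcohol in step 1, triazolium salt in step 3) are assigned by analogy; if either proves opposite, its enantiomer is used and nothing else changes.

**Step 1**
Reactants: 1 3,4-dimethoxybenzaldehyde; 2 methyl prop-2-yn-1-yl carbonate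
Product: 6 (2E,4R)-4-acetoxy-4-(3,4-dimethoxyphenyl)but-2-en-1-yl methyl carbonate, via alkenylborane 3 (not isolated), via alkenylzinc 4 (not isolated), via zinc alkoxide 5 (not isolated)
Conditions: 2, Cy2BH, toluene, 0 → 23 °C; Et2Zn, −78 °C; (2R)-3-exo-morpholinoisoborneol (5 mol%), then 1, −10 °C; Ac2O, 4-(dimethylamino)pyridine (5 mol%), 0 °C; aq. NH4Cl
Reagents that add atoms: acetic anhydride, CC(=O)OC(C)=O
Why: Syn hydroboration fixes the E alkene, boron-to-zinc exchange gives an alkenylzinc whose amino-alcohol-catalysed addition to the aldehyde (catalytic asymmetric alkenylzinc addition, Oppolzer type) sets the (R) carbinol centre under ligand control, and the zinc alkoxide is acetylated in the same flask, the mild zinc reagents leaving the carbonate untouched.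

**Step 2**
Reactants: 7 (E)-3-(4-hydroxy-3-methoxyphenyl)prop-2-enal (coniferaldehyde)
Product: 8 (E)-3-{3-methoxy-4-[tri(propan-2-yl)silyloxy]phenyl}prop-2-enal
Conditions: i-Pr3SiCl, imidazole, DMF, 23 °C
Reagents that add atoms: chlorotri(propan-2-yl)silane, CC(C)[Si](Cl)(C(C)C)C(C)C
Why: Silyl ether protection of the phenol; the bulky silyl group survives methoxide, amide base and the carbene and is removed by fluoride.

**Step 3 (key step)**
Reactants: 6 (2E,4R)-4-acetoxy-4-(3,4-dimethoxyphenyl)but-2-en-1-yl methyl carbonate; 8 (E)-3-{3-methoxy-4-[tri(propan-2-yl)silyloxy]phenyl}prop-2-enal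
Product: 11 methyl (1R,2R,6S)-2-(3,4-dimethoxyphenyl)-6-{3-methoxy-4-[tri(propan-2-yl)silyloxy]phenyl}cyclohex-3-ene-1-carboxylate, via azolium enolate 9 (not isolated), via acyl azolium 10 (not isolated)
Conditions: Pd(PPh3)4 (5 mol%), (5aS,10bR)-2-mesityl-5a,10b-dihydro-4H,6H-indeno[2,1-b][1,2,4]triazolo[4,3-d][1,4]oxazin-2-ium chloride (10 mol%), i-Pr2NEt (20 mol%), 4 Å molecular sieves, THF, 23 °C
Reagents that add atoms: none
Why: Proposed new method: the carbene turns the enal into its Breslow homoenolate, whose normally electrophilic β-carbon attacks the CH2 terminus of the π-allyl that zerovalent palladium forms from the primary carbonate (ionised far faster than the acetate), the N-mesityl aminoindanol carbene setting the (6S) centre; palladium, already on the new E alkene, then ionises the benzylic acetate, the syn π-allyl turns anti at its chain-bearing terminus by an η3–η1–η3 flip (the only geometry that can close a cyclohexene, and one that puts the metal on the other face of the benzylic carbon), and azolium enolate 9 closes the ring by chair-like 6-endo attack anti to the metal, so the (4R) acetate becomes the (2R) ring carbon by net inversion with all three substituents equatorial (C1 R), after which the methoxide freed from the carbonate cleaves acyl azolium 10 to the methyl ester; the closest known reaction types are cooperative carbene/palladium umpolung annulations of enals with π-allylpalladium species, allylation of carbene-bound enolates by iridium π-allyls and palladium double allylic alkylation of but-2-ene-1,4-diyl diesters.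

**Step 4**
Reactants: 11 methyl (1R,2R,6S)-2-(3,4-dimethoxyphenyl)-6-{3-methoxy-4-[tri(propan-2-yl)silyloxy]phenyl}cyclohex-3-ene-1-carboxylate; 12 (E)-4-(4-hydroxy-3-methoxyphenyl)but-3-en-2-one (dehydrozingerone)
Product: 14 (2Z,4E)-1-[(1R,2R,6S)-2-(3,4-dimethoxyphenyl)-6-{3-methoxy-4-[tri(propan-2-yl)silyloxy]phenyl}cyclohex-3-en-1-yl]-3-hydroxy-5-(4-hydroxy-3-methoxyphenyl)penta-2,4-dien-1-one, via dilithium dianion 13 (not isolated)
Conditions: 12 (3 equiv), LiN(SiMe3)2 (6.2 equiv), THF, −78 → 0 °C; then 11, 0 → 45 °C; aq. NH4Cl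
Reagents that add atoms: none
Why: Crossed Claisen condensation in which the phenoxide-enolate dianion 13 is C-acylated at its methyl terminus and deprotonation of the new β-diketone makes the step irreversible; the phenoxide suppresses self-Michael addition of the enone and the basic medium levels ring C1 to the all-equatorial (1R) arrangement, so no stereocentre is at risk.

**Step 5**
Reactants: 14 (2Z,4E)-1-[(1R,2R,6S)-2-(3,4-dimethoxyphenyl)-6-{3-methoxy-4-[tri(propan-2-yl)silyloxy]phenyl}cyclohex-3-en-1-yl]-3-hydroxy-5-(4-hydroxy-3-methoxyphenyl)penta-2,4-dien-1-one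
Product: 15 (2Z,4E)-1-[(1R,2R,6S)-2-(3,4-dimethoxyphenyl)-6-(4-hydroxy-3-methoxyphenyl)cyclohex-3-en-1-yl]-3-hydroxy-5-(4-hydroxy-3-methoxyphenyl)penta-2,4-dien-1-one (CNP0290899.1)
Conditions: Bu4NF, AcOH, THF, 0 °C
Reagents that add atoms: none
Why: Fluoride cleavage of the aryl silyl ether (desilylation), buffered with acetic acid so that the base-sensitive enolised β-diketone and the epimerisable C1 are untouched.

**Compound list**
1 | 3,4-dimethoxybenzaldehyde | COc1ccc(C=O)cc1OC | starting material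
2 | methyl prop-2-yn-1-yl carbonate | COC(=O)OCC#C | starting material
3 | dicyclohexyl[(E)-3-(methoxycarbonyloxy)prop-1-en-1-yl]borane | COC(=O)OC/C=C/B(C1CCCCC1)C1CCCCC1 | intermediate (not isolated)
4 | ethyl[(E)-3-(methoxycarbonyloxy)prop-1-en-1-yl]zinc | CC[Zn]/C=C/COC(=O)OC | intermediate (not isolated)
5 | ethylzinc (1R,2E)-1-(3,4-dimethoxyphenyl)-4-(methoxycarbonyloxy)but-2-en-1-olate | COC(=O)OC/C=C/[C@@H](O[Zn]CC)c1ccc(OC)c(OC)c1 | intermediate (not isolated)
6 | (2E,4R)-4-acetoxy-4-(3,4-dimethoxyphenyl)but-2-en-1-yl methyl carbonate | COC(=O)OC/C=C/[C@@H](OC(C)=O)c1ccc(OC)c(OC)c1 | intermediate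
7 | (E)-3-(4-hydroxy-3-methoxyphenyl)prop-2-enal | COc1cc(/C=C/C=O)ccc1O | starting material
8 | (E)-3-{3-methoxy-4-[tri(propan-2-yl)silyloxy]phenyl}prop-2-enal | COc1cc(/C=C/C=O)ccc1O[Si](C(C)C)(C(C)C)C(C)C | intermediate
9 | triazolium enolate after the first allylation: (3S,5E,7R)-7-acetoxy-hept-5-enoyl chain bound to the carbene, enolate geometry not assigned | [O-]C(=C[C@@H](c1ccc(O[Si](C(C)C)(C(C)C)C(C)C)c(OC)c1)C/C=C/[C@@H](OC(C)=O)c1ccc(OC)c(OC)c1)c1n2c(n[n+]1-c1c(C)cc(C)cc1C)CO[C@H]1Cc3ccccc3[C@@H]21 | intermediate (not isolated)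
10 | (1R,2R,6S)-cyclohex-3-ene-1-carbonyl triazolium acetate (cyclised acyl azolium) | CC(=O)[O-].O=C([C@@H]1[C@@H](c2ccc(O[Si](C(C)C)(C(C)C)C(C)C)c(OC)c2)CC=C[C@H]1c1ccc(OC)c(OC)c1)c1n2c(n[n+]1-c1c(C)cc(C)cc1C)CO[C@H]1Cc3ccccc3[C@@H]21 | intermediate (not isolated)
11 | methyl (1R,2R,6S)-2-(3,4-dimethoxyphenyl)-6-{3-methoxy-4-[tri(propan-2-yl)silyloxy]phenyl}cyclohex-3-ene-1-carboxylate | COC(=O)[C@@H]1[C@@H](c2ccc(O[Si](C(C)C)(C(C)C)C(C)C)c(OC)c2)CC=C[C@H]1c1ccc(OC)c(OC)c1 | intermediate
12 | (E)-4-(4-hydroxy-3-methoxyphenyl)but-3-en-2-one | COc1cc(/C=C/C(C)=O)ccc1O | starting material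
13 | dilithium dianion of 12 (phenoxide and methyl-side enolate) | [Li+].[Li+].COc1cc(/C=C/C(=C)[O-])ccc1[O-] | intermediate (not isolated)
14 | (2Z,4E)-1-[(1R,2R,6S)-2-(3,4-dimethoxyphenyl)-6-{3-methoxy-4-[tri(propan-2-yl)silyloxy]phenyl}cyclohex-3-en-1-yl]-3-hydroxy-5-(4-hydroxy-3-methoxyphenyl)penta-2,4-dien-1-one | COc1cc(/C=C/C(O)=C/C(=O)[C@@H]2[C@@H](c3ccc(O[Si](C(C)C)(C(C)C)C(C)C)c(OC)c3)CC=C[C@H]2c2ccc(OC)c(OC)c2)ccc1O | intermediate
15 | (2Z,4E)-1-[(1R,2R,6S)-2-(3,4-dimethoxyphenyl)-6-(4-hydroxy-3-methoxyphenyl)cyclohex-3-en-1-yl]-3-hydroxy-5-(4-hydroxy-3-methoxyphenyl)penta-2,4-dien-1-one | COc1cc(/C=C/C(O)=C/C(=O)[C@@H]2[C@@H](c3ccc(O)c(OC)c3)CC=C[C@H]2c2ccc(OC)c(OC)c2)ccc1O | target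

**Totals**
Total step count: 5. Longest linear sequence: 4 (step 1 or step 2, then steps 3, 4, 5).

**Steps most likely to fail**

Step 3 (highest risk). Three catalytic events must follow one another. Likely failures are protonation of the homoenolate or of enolate 9 before the second allylation (saturated or open-chain esters), ionisation of the acetate before the carbonate (regioisomers), and β-hydride loss from the second π-allyl (trienes). Minor enantiomers of either partner end up as diastereomers and are removed by chromatography.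
Fallback: the two bonds are made separately and the ring is closed by olefin metathesis. Setting out from 8, the same carbene/Pd(PPh3)4 pair with plain allyl methyl carbonate gives methyl (3S)-3-{3-methoxy-4-[tri(propan-2-yl)silyloxy]phenyl}hex-5-enoate F1. LiN(i-Pr)2 and Me3SiCl convert it to its trimethylsilyl ketene acetal F2. This is allylated at the branched position by (E)-3-(3,4-dimethoxyphenyl)prop-2-en-1-yl methyl carbonate F3 (from bought 3,4-dimethoxycinnamyl alcohol and ClCO2Me), using [Ir(cod)Cl]2, a binaphthol phosphoramidite and ZnF2, to give methyl (2RS,3S)-2-[(1R)-1-(3,4-dimethoxyphenyl)prop-2-en-1-yl]-3-{3-methoxy-4-[tri(propan-2-yl)silyloxy]phenyl}hex-5-enoate F4. Second-generation Grubbs catalyst closes the ring, and the route is rejoined at 11; the C1 epimer that accompanies it is levelled by the base of step 4.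

Step 4. The ester carbonyl of 11 sits between two aryl-bearing carbons and may be too hindered to acylate the dianion.
Fallback: the carbonyl is attacked at the aldehyde level. Setting out from 11, i-Bu2AlH (CH2Cl2, −78 °C) gives (1R,2R,6S)-2-(3,4-dimethoxyphenyl)-6-{3-methoxy-4-[tri(propan-2-yl)silyloxy]phenyl}cyclohex-3-ene-1-carbaldehyde F5. Compound 12 is silylated (i-Pr3SiCl, imidazole) to (E)-4-{3-methoxy-4-[tri(propan-2-yl)silyloxy]phenyl}but-3-en-2-one F6, whose lithium enolate (LiN(SiMe3)2, −78 °C) adds to F5 to give the aldol (E)-5-hydroxy-5-[(1R,2R,6S)-2-(3,4-dimethoxyphenyl)-6-{3-methoxy-4-[tri(propan-2-yl)silyloxy]phenyl}cyclohex-3-en-1-yl]-1-{3-methoxy-4-[tri(propan-2-yl)silyloxy]phenyl}pent-1-en-3-one F7. Dess–Martin periodinane oxidises it to the bis-silyl ether of the target F8, and Bu4NF/AcOH as in step 5 removes both silyl groups, rejoining the route at 15.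

Step 1. The carbonate-bearing alkenylzinc may add with poor selectivity, and the electron-rich benzylic allylic acetate 6 may racemise or rearrange on isolation.
Fallback: the stereocentre is taken from an enzymatic resolution and the alkene from cross-metathesis. Setting out from 1, CH2=CHMgBr gives racemic 1-(3,4-dimethoxyphenyl)prop-2-en-1-ol F9. Candida antarctica lipase B with vinyl acetate acetylates only the (R) alcohol, giving (1R)-1-(3,4-dimethoxyphenyl)prop-2-en-1-yl acetate F10. Cross-metathesis of F10 with allyl methyl carbonate (second-generation Hoveyda–Grubbs catalyst) gives the E alkene and rejoins the route at 6.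

**Further compounds**
F1 | step 3 | methyl (3S)-3-{3-methoxy-4-[tri(propan-2-yl)silyloxy]phenyl}hex-5-enoate | COC(=O)C[C@@H](c1ccc(O[Si](C(C)C)(C(C)C)C(C)C)c(OC)c1)CC=C
F2 | step 3 | trimethylsilyl ketene acetal of F1 (geometry not assigned) | COC(O[Si](C)(C)C)=C[C@@H](c1ccc(O[Si](C(C)C)(C(C)C)C(C)C)c(OC)c1)CC=C
F3 | step 3 | (E)-3-(3,4-dimethoxyphenyl)prop-2-en-1-yl methyl carbonate | COC(=O)OC/C=C/c1ccc(OC)c(OC)c1
F4 | step 3 | methyl (2RS,3S)-2-[(1R)-1-(3,4-dimethoxyphenyl)prop-2-en-1-yl]-3-{3-methoxy-4-[tri(propan-2-yl)silyloxy]phenyl}hex-5-enoate | COC(=O)C([C@@H](c1ccc(O[Si](C(C)C)(C(C)C)C(C)C)c(OC)c1)CC=C)[C@@H](C=C)c1ccc(OC)c(OC)c1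
F5 | step 4 | (1R,2R,6S)-2-(3,4-dimethoxyphenyl)-6-{3-methoxy-4-[tri(propan-2-yl)silyloxy]phenyl}cyclohex-3-ene-1-carbaldehyde | O=C[C@@H]1[C@@H](c2ccc(O[Si](C(C)C)(C(C)C)C(C)C)c(OC)c2)CC=C[C@H]1c1ccc(OC)c(OC)c1
F6 | step 4 | (E)-4-{3-methoxy-4-[tri(propan-2-yl)silyloxy]phenyl}but-3-en-2-one | COc1cc(/C=C/C(C)=O)ccc1O[Si](C(C)C)(C(C)C)C(C)C
F7 | step 4 | (E)-5-hydroxy-5-[(1R,2R,6S)-2-(3,4-dimethoxyphenyl)-6-{3-methoxy-4-[tri(propan-2-yl)silyloxy]phenyl}cyclohex-3-en-1-yl]-1-{3-methoxy-4-[tri(propan-2-yl)silyloxy]phenyl}pent-1-en-3-one (carbinol epimers) | COc1cc(/C=C/C(=O)CC(O)[C@@H]2[C@@H](c3ccc(O[Si](C(C)C)(C(C)C)C(C)C)c(OC)c3)CC=C[C@H]2c2ccc(OC)c(OC)c2)ccc1O[Si](C(C)C)(C(C)C)C(C)C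
F8 | step 4 | bis[tri(propan-2-yl)silyl] ether of the target | COc1cc(/C=C/C(O)=C/C(=O)[C@@H]2[C@@H](c3ccc(O[Si](C(C)C)(C(C)C)C(C)C)c(OC)c3)CC=C[C@H]2c2ccc(OC)c(OC)c2)ccc1O[Si](C(C)C)(C(C)C)C(C)C
F9 | step 1 | racemic 1-(3,4-dimethoxyphenyl)prop-2-en-1-ol | C=CC(O)c1ccc(OC)c(OC)c1
F10 | step 1 | (1R)-1-(3,4-dimethoxyphenyl)prop-2-en-1-yl acetate | C=C[C@@H](OC(C)=O)c1ccc(OC)c(OC)c1
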